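**Retrosynthetic overview**
1. The C8 ester comes from the 8β-alcohol and (Z)-4-acetoxy-2-methylbut-2-enoic acid; the C12 acid comes from late allylic oxidation of the C7 isopropenyl group; the C6/C15 diol is held as a silylene until the last step.
2. The 5α-C(=CH2)CH2OH and 6α-OH pair comes from hydride opening of a cis-fused α-methylene γ-lactone; the 8β-OH from a ketone; the C10 methyl/vinyl centre from copper-catalysed vinyl addition to a β-methyl enone made by allylic oxidation.
3. Key C5–C4 bond: Johnson–Claisen [3,3] rearrangement from the 9α-hydroxyl of a cis-cyclohex-2-ene-1,4-diol, after which the 6α-hydroxyl closes the lactone.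
4. The cis-diol comes from the endoperoxide formed by [4+2] cycloaddition of singlet oxygen, anti to the isopropenyl group, to the cyclohexadiene made from (R)-carvone by a Shapiro reaction; carvone supplies C7 and every ring carbon.
5. Ring order: carbocycle bought in carvone; 2,3-dioxabicyclo[2.2.2]octene ring (cycloaddition, opened at once); γ-lactone ring (Claisen/lactonisation, opened by hydride); silylene ring (temporary).

Convention: ring atoms carry elemane numbers (C5–C10; C5 bears the C3/C4/C15 unit, C7 the C11–C13 unit, C10 the C14 methyl and the C1=C2 vinyl); β is the ring face of the C7 side chain, α the opposite face.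

**Route**

Step 1
Reactants: 1 (R)-(−)-carvone
Product: 2 (R)-carvone tosylhydrazone
Conditions: TsNHNH2 (1.05 equiv), EtOH, 50 °C then 0 °C (crystallise)
Reagents that add atoms: p-toluenesulfonyl hydrazide, Cc1ccc(cc1)S(=O)(=O)NN
Why: Hydrazone condensation at the ketone gives the crystalline tosylhydrazone needed for the Shapiro reaction and does not touch the C7 stereocentre.

Step 2
Reactants: 2 (R)-carvone tosylhydrazone
Product: 4 (5R)-2-methyl-5-(prop-1-en-2-yl)cyclohexa-1,3-diene, via vinyllithium 3 (not isolated)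
Conditions: MeLi (2.2 equiv), TMEDA, Et2O, −78 → 20 °C; then H2O, 0 °C
Reagents that add atoms: none
Why: Shapiro reaction: the dianion, deprotonated at the only sp3 α-carbon, loses sulfinate and N2 to a vinyllithium that is protonated to the ring diene, with C7 untouched.

Step 3
Reactants: 4 (5R)-2-methyl-5-(prop-1-en-2-yl)cyclohexa-1,3-diene
Product: 6 (1R,4R,5S)-2-methyl-5-(prop-1-en-2-yl)cyclohex-2-ene-1,4-diol (6α,9α-diol), via endoperoxide 5 (not isolated)
Conditions: O2, hν, tetraphenylporphyrin (0.5 mol %), CH2Cl2, −78 °C; then thiourea (1.2 equiv), MeOH, 20 °C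
Reagents that add atoms: dioxygen, O=O
Why: Singlet oxygen adds to the cisoid diene in a [4+2] cycloaddition on the face opposite the adjacent isopropenyl group, so both new C–O bonds (C6 and C9) are α, and thiourea cleaves only the O–O bond; the minor syn diol is removed by chromatography.

Step 4
Reactants: 6 (1R,4R,5S)-2-methyl-5-(prop-1-en-2-yl)cyclohex-2-ene-1,4-diol
Product: 9 (3aR,7S,7aS)-4-methyl-7-(prop-1-en-2-yl)-3a,6,7,7a-tetrahydro-1-benzofuran-2(3H)-one (cis-fused 6α,15-lactone), via ketene acetal 7 (not isolated), via hydroxy ester 8 (not isolated)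
Conditions: MeC(OEt)3 (6 equiv), EtCO2H (0.1 equiv), xylene, 140 °C, EtOH distilled off
Reagents that add atoms: triethyl orthoacetate, CC(OCC)(OCC)OCC
Why: Johnson–Claisen [3,3]-sigmatropic rearrangement: the pseudoaxial 9α-O ketene acetal delivers the acetate carbon suprafacially to C5 on the α face (a secondary centre, whereas the pseudoequatorial 6-O unit would have to build a quaternary one), and the cis 6α-OH then lactonises.

Step 5
Reactants: 9 (3aR,7S,7aS)-4-methyl-7-(prop-1-en-2-yl)-3a,6,7,7a-tetrahydro-1-benzofuran-2(3H)-one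
Product: 10 (3aR,7S,7aR)-4-methyl-7-(prop-1-en-2-yl)-3a,7a-dihydro-1-benzofuran-2,6(3H,7H)-dione (C8 ketone conjugated to C9=C10)
Conditions: CrO3 (15 equiv), 3,5-dimethylpyrazole (15 equiv), CH2Cl2, −20 °C
Reagents that add atoms: chromium trioxide, O=[Cr](=O)=O
Why: Allylic oxidation with CrO3–3,5-dimethylpyrazole attacks the only allylic methylene of the trisubstituted alkene (C8), as in the α-pinene to verbenone case, because the other allylic site (C5) is a tertiary ring-fusion carbon; no stereocentre is formed.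

Step 6
Reactants: 10 (3aR,7S,7aR)-4-methyl-7-(prop-1-en-2-yl)-3a,7a-dihydro-1-benzofuran-2,6(3H,7H)-dione
Product: 12 (3aR,4R,7S,7aR)-4-ethenyl-4-methyl-7-(prop-1-en-2-yl)tetrahydro-1-benzofuran-2,6(3H,7H)-dione (10β-vinyl 10α-methyl keto lactone), via silyl enol ether 11 (not isolated)
Conditions: CH2=CHMgBr (1.5 equiv), CuBr·SMe2 (10 mol %), TMSCl, HMPA, THF, −78 °C; then 10% aq. citric acid, 0 °C
Reagents that add atoms: vinylmagnesium bromide, C=C[Mg]Br
Why: TMSCl-accelerated copper-catalysed conjugate addition puts the vinyl group on C10 from the convex β face, anti to the α-oriented lactone carbon on C5, which sets the quaternary centre as vinyl β and methyl α.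

Step 7
Reactants: 12 (3aR,4R,7S,7aR)-4-ethenyl-4-methyl-7-(prop-1-en-2-yl)tetrahydro-1-benzofuran-2,6(3H,7H)-dione
Product: 13 (3aR,4R,6R,7R,7aR)-4-ethenyl-6-hydroxy-4-methyl-7-(prop-1-en-2-yl)hexahydro-1-benzofuran-2(3H)-one (8β-hydroxy lactone)
Conditions: LiBH(s-Bu)3 (1.1 equiv), THF, −78 °C; aq. NH4Cl
Reagents that add atoms: none
Why: Bulky-hydride ketone reduction: hydride arrives equatorially from the α face because the β-axial path is blocked by the axial C10 vinyl group, giving the axial 8β-alcohol cis to the C7 side chain, and the lactone survives at −78 °C.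

Step 8
Reactants: 13 8β-hydroxy lactone
Product: 16 8β-hydroxy α-methylene lactone (C4=C3 exocyclic methylene), via Mannich base 14 (not isolated), via ammonium iodide 15 (not isolated)
Conditions: LiN(i-Pr)2 (2.3 equiv), THF, −78 °C; CH2=NMe2+ I− (2.5 equiv), −78 → 20 °C; then MeI, MeOH, 20 °C; then aq. NaHCO3, CH2Cl2, 20 °C
Reagents that add atoms: N,N-dimethylmethyleneiminium iodide (Eschenmoser's salt), C=[N+](C)C.[I-]
Why: α-Methylenation: the lactone enolate (formed beside the C8 alkoxide) undergoes a Mannich reaction, and quaternisation then Hofmann-type elimination gives the exocyclic alkene; the C4 epimers of 14 and 15 converge and no ring stereocentre changes.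

Step 9
Reactants: 16 8β-hydroxy α-methylene lactone
Product: 17 6α,8β,15-triol [5α-(3-hydroxyprop-1-en-2-yl), 7β-isopropenyl, 10β-vinyl, 10α-methyl]
Conditions: i-Bu2AlH (4 equiv), CH2Cl2, −78 → 0 °C; aq. potassium sodium tartrate
Reagents that add atoms: none
Why: i-Bu2AlH reduces the α-methylene lactone by 1,2-addition through the lactol to the 2-methylene-1,4-diol, releasing the 6α-OH and the C15 allylic alcohol without conjugate reduction.

Step 10
Reactants: 17 6α,8β,15-triol
Product: 18 6α,15-O-(di-tert-butylsilanediyl) derivative of 17 (8β-OH free)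
Conditions: t-Bu2Si(OTf)2 (1.05 equiv), 2,6-lutidine, CH2Cl2, 0 °C
Reagents that add atoms: di-tert-butylsilyl bis(trifluoromethanesulfonate), CC(C)(C)[Si](OS(=O)(=O)C(F)(F)F)(OS(=O)(=O)C(F)(F)F)C(C)(C)C
Why: Cyclic silylene protection: the reagent silylates the primary C15 hydroxyl and closes on the neighbouring cis 6α-OH as a seven-membered 1,4-diol silylene, while the trans-1,3 related 8β-OH cannot bridge and stays free.

Step 11
Reactants: 19 3-methylfuran-2(5H)-one
Product: 21 (2Z)-4-(acetyloxy)-2-methylbut-2-enoic acid, via sodium hydroxy-enoate 20 (not isolated)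
Conditions: NaOH (1.0 equiv), H2O–MeOH, 20 °C, evaporate; then Ac2O, DMAP (cat.), pyridine, 0 → 20 °C; cold 1 M HCl
Reagents that add atoms: sodium hydroxide, [Na+].[OH-]; acetic anhydride, CC(=O)OC(C)=O
Why: Saponification of the butenolide gives the hydroxy-enoate with the Z geometry fixed by the ring, and acetylation of the primary alcohol before acidification prevents relactonisation.

Step 12
Reactants: 18 6α,15-O-silylene 8β-alcohol; 21 (2Z)-4-(acetyloxy)-2-methylbut-2-enoic acid
Product: 23 8β-[(2Z)-4-acetoxy-2-methylbut-2-enoyl] ester of 18, via mixed anhydride 22 (not isolated)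
Conditions: 21, 2,4,6-Cl3C6H2COCl, Et3N, toluene, 20 °C; then 18, DMAP (0.2 equiv), toluene, 40 °C
Reagents that add atoms: none
Why: Yamaguchi esterification: the only free hydroxyl (8β) attacks the unhindered carbonyl of the mixed anhydride with retention at C8, and the low DMAP loading preserves the Z enoate.

Step 13
Reactants: 23 8β-ester
Product: 25 enal (C12 aldehyde on the C7 2-propenyl unit), via allylic alcohol 24 (not isolated)
Conditions: SeO2 (0.3 equiv), t-BuOOH (3 equiv), CH2Cl2, 0 → 20 °C; filter; then MnO2 (20 equiv), CH2Cl2, 20 °C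
Reagents that add atoms: selenium dioxide, O=[Se]=O; tert-butyl hydroperoxide, CC(C)(C)OO
Why: Allylic oxidation (ene reaction then [2,3]-sigmatropic shift) hydroxylates the methyl of the isopropenyl group, the only electron-rich alkene with a free allylic methyl (the C4 methylene is deactivated by its allylic silyloxy carbon and the vinyl group has no allylic hydrogen), and MnO2 takes the allylic alcohol to the enal.

Step 14
Reactants: 25 enal
Product: 26 silylene-protected acrylic acid (C12 acid)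
Conditions: NaClO2, NaH2PO4, 2-methyl-2-butene, t-BuOH–H2O, 0 → 20 °C
Reagents that add atoms: sodium chlorite, [Na+].[O-]Cl=O
Why: Pinnick oxidation converts the enal to the acid under buffered conditions, with the hypochlorite scavenger protecting the four alkenes and the esters left intact.

Step 15
Reactants: 26 silylene-protected acid
Product: 27 target CNP0261293.1
Conditions: HF·pyridine, pyridine, THF, 0 → 20 °C
Reagents that add atoms: none
Why: Buffered fluoride desilylation cleaves both Si–O bonds of the silylene and leaves the acetate, the enoate ester and the hydroxy acid untouched.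

**Compound list**
1 | (R)-(−)-carvone; (5R)-2-methyl-5-(prop-1-en-2-yl)cyclohex-2-en-1-one | CC1=CC[C@@H](C(C)=C)CC1=O | starting material
2 | (R)-carvone tosylhydrazone; N'-[(5R)-2-methyl-5-(prop-1-en-2-yl)cyclohex-2-en-1-ylidene]-4-methylbenzenesulfonohydrazide | CC1=CC[C@@H](C(C)=C)CC1=NNS(=O)(=O)c1ccc(C)cc1 | intermediate
3 | (5R)-3-lithio-2-methyl-5-(prop-1-en-2-yl)cyclohexa-1,3-diene | CC1=CC[C@@H](C(C)=C)C=C1[Li] | intermediate
4 | (5R)-2-methyl-5-(prop-1-en-2-yl)cyclohexa-1,3-diene | CC1=CC[C@@H](C(C)=C)C=C1 | intermediate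
5 | 5-methyl-7-(prop-1-en-2-yl)-2,3-dioxabicyclo[2.2.2]oct-5-ene, peroxide bridge anti to the isopropenyl group | CC1=C[C@H]2OO[C@@H]1C[C@H]2C(C)=C | intermediate
6 | (1R,4R,5S)-2-methyl-5-(prop-1-en-2-yl)cyclohex-2-ene-1,4-diol (6α,9α-diol, both OH trans to isopropenyl) | CC1=C[C@@H](O)[C@H](C(C)=C)C[C@H]1O | intermediate
7 | 9-O-(1-ethoxyethenyl) ketene acetal of 6 | CC1=C[C@@H](O)[C@H](C(C)=C)C[C@H]1OC(=C)OCC | intermediate
8 | ethyl 2-[(1R,5S,6S)-6-hydroxy-2-methyl-5-(prop-1-en-2-yl)cyclohex-2-en-1-yl]acetate | CC1=CC[C@@H](C(C)=C)[C@H](O)[C@@H]1CC(=O)OCC | intermediate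
9 | (3aR,7S,7aS)-4-methyl-7-(prop-1-en-2-yl)-3a,6,7,7a-tetrahydro-1-benzofuran-2(3H)-one (cis-fused 6α,15-lactone) | CC1=CC[C@@H](C(C)=C)[C@H](O2)[C@@H]1CC2=O | intermediate
10 | (3aR,7S,7aR)-4-methyl-7-(prop-1-en-2-yl)-3a,7a-dihydro-1-benzofuran-2,6(3H,7H)-dione | CC1=CC(=O)[C@@H](C(C)=C)[C@H](O2)[C@@H]1CC2=O | intermediate
11 | C8 trimethylsilyl enol ether of 12 (C8=C9) | C=C[C@@]1(C)C=C(O[Si](C)(C)C)[C@@H](C(C)=C)[C@H](O2)[C@@H]1CC2=O | intermediate
12 | (3aR,4R,7S,7aR)-4-ethenyl-4-methyl-7-(prop-1-en-2-yl)tetrahydro-1-benzofuran-2,6(3H,7H)-dione | C=C[C@@]1(C)CC(=O)[C@@H](C(C)=C)[C@H](O2)[C@@H]1CC2=O | intermediate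
13 | (3aR,4R,6R,7R,7aR)-4-ethenyl-6-hydroxy-4-methyl-7-(prop-1-en-2-yl)hexahydro-1-benzofuran-2(3H)-one | C=C[C@@]1(C)C[C@@H](O)[C@@H](C(C)=C)[C@H](O2)[C@@H]1CC2=O | intermediate
14 | 3-[(dimethylamino)methyl] derivative of 13 (Mannich base, C4 epimers) | C=C[C@@]1(C)C[C@@H](O)[C@@H](C(C)=C)[C@H](O2)[C@@H]1C(CN(C)C)C2=O | intermediate
15 | trimethylammonium iodide of 14 | C=C[C@@]1(C)C[C@@H](O)[C@@H](C(C)=C)[C@H](O2)[C@@H]1C(C[N+](C)(C)C)C2=O.[I-] | intermediate
16 | 3-methylidene analogue of 13 (8β-hydroxy α-methylene lactone) | C=C[C@@]1(C)C[C@@H](O)[C@@H](C(C)=C)[C@H](O2)[C@@H]1C(=C)C2=O | intermediate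
17 | triol: 10β-ethenyl-5α-(3-hydroxyprop-1-en-2-yl)-10α-methyl-7β-(prop-1-en-2-yl)cyclohexane-6α,8β-diol (elemane locants) | C=C[C@@]1(C)C[C@@H](O)[C@@H](C(C)=C)[C@H](O)[C@@H]1C(=C)CO | intermediate
18 | 6α,15-O-(di-tert-butylsilanediyl) derivative of 17, 8β-OH free | C=C[C@@]1(C)C[C@@H](O)[C@@H](C(C)=C)[C@H](O2)[C@@H]1C(=C)CO[Si]2(C(C)(C)C)C(C)(C)C | intermediate
19 | 3-methylfuran-2(5H)-one | CC1=CCOC1=O | starting material
20 | sodium (2Z)-4-hydroxy-2-methylbut-2-enoate | [Na+].[O-]C(=O)/C(C)=C\CO | intermediate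
21 | (2Z)-4-(acetyloxy)-2-methylbut-2-enoic acid | OC(=O)/C(C)=C\COC(C)=O | intermediate
22 | (2Z)-4-(acetyloxy)-2-methylbut-2-enoic 2,4,6-trichlorobenzoic anhydride | O=C(OC(=O)/C(C)=C\COC(C)=O)c1c(Cl)cc(Cl)cc1Cl | intermediate
23 | 8β-[(2Z)-4-acetoxy-2-methylbut-2-enoyl] ester of 18 | C=C[C@@]1(C)C[C@@H](OC(=O)/C(C)=C\COC(C)=O)[C@@H](C(C)=C)[C@H](O2)[C@@H]1C(=C)CO[Si]2(C(C)(C)C)C(C)(C)C | intermediate
24 | C12 allylic alcohol of 23 [7β-(3-hydroxyprop-1-en-2-yl)] | C=C[C@@]1(C)C[C@@H](OC(=O)/C(C)=C\COC(C)=O)[C@@H](C(=C)CO)[C@H](O2)[C@@H]1C(=C)CO[Si]2(C(C)(C)C)C(C)(C)C | intermediate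
25 | C12 enal of 23 [7β-(3-oxoprop-1-en-2-yl)] | C=C[C@@]1(C)C[C@@H](OC(=O)/C(C)=C\COC(C)=O)[C@@H](C(=C)C=O)[C@H](O2)[C@@H]1C(=C)CO[Si]2(C(C)(C)C)C(C)(C)C | intermediate
26 | C12 acid of 23 [7β-(1-carboxyethenyl)], silylene intact | C=C[C@@]1(C)C[C@@H](OC(=O)/C(C)=C\COC(C)=O)[C@@H](C(=C)C(=O)O)[C@H](O2)[C@@H]1C(=C)CO[Si]2(C(C)(C)C)C(C)(C)C | intermediate
27 | CNP0261293.1; (5S,6R,7S,8R,10R) by elemane numbering: 8β-[(2Z)-4-acetoxy-2-methylbut-2-enoyloxy]-6α,15-dihydroxyelema-1,3,11(13)-trien-12-oic acid | C=C[C@@]1(C)C[C@@H](OC(=O)/C(C)=C\COC(C)=O)[C@@H](C(=C)C(=O)O)[C@H](O)[C@@H]1C(=C)CO | target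

**Totals**
Total step count: 15. Longest linear sequence: 14 steps (steps 1–10 and 12–15, from (R)-carvone); step 11 makes the side-chain acid.

**Three steps most likely to fail**

Step 2 (Shapiro reaction). The C7–H of diene 4 is doubly allylic, so excess organolithium can racemise or aromatise it. The fallback sets out from 1 and comes back at 4. Kinetic deprotonation of 1 (LiN(i-Pr)2, THF, −78 °C) and O-sulfonylation with PhNTf2 give the cross-conjugated dienyl triflate F1. This is reduced with Pd(OAc)2/PPh3, Bu3N and HCO2H (DMF, 60 °C) to diene 4, which then never meets a strong base.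

Step 5 (allylic oxidation). Competing attack at the tertiary allylic C5–H or at the isopropenyl group, or over-oxidation, could make the enone yield poor. The fallback sets out from 9 and comes back at 10. mCPBA (NaHCO3, CH2Cl2, 0 °C) epoxidises the more electron-rich trisubstituted ring alkene to the 9β,10β-epoxide F2. PhSeNa (from PhSeSePh and NaBH4, EtOH) opens it at C9 to the 10β-hydroxy-9α-phenylselanyl lactone F3. H2O2 (THF, 0 °C) gives the selenoxide F4, whose syn-elimination can only go toward C8 and yields the tertiary allylic alcohol F5. Pyridinium chlorochromate (CH2Cl2) then carries out the oxidative 1,3-transposition (chromate ester [3,3] shift) to enone 10.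

Step 13 (late SeO2 oxidation). With four other alkenes present, selectivity for the isopropenyl methyl or the conversion may be inadequate. The fallback sets out from 23 and comes back at 25. Ene-type chlorination of the isopropenyl group with Ca(OCl)2 and solid CO2 (CH2Cl2–H2O, 0 °C) gives the allylic chloride F6. N-methylmorpholine N-oxide (MeCN, 50 °C) then oxidises it to enal 25, without selenium and without the separate MnO2 stage.

**Further compounds**
F1 | step 2 | (3R)-6-methyl-3-(prop-1-en-2-yl)cyclohexa-1,5-dien-1-yl trifluoromethanesulfonate | CC1=CC[C@@H](C(C)=C)C=C1OS(=O)(=O)C(F)(F)F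
F2 | step 5 | 9β,10β-epoxide of lactone 9 | C[C@]1(O2)[C@@H]2C[C@@H](C(C)=C)[C@H](O3)[C@@H]1CC3=O
F3 | step 5 | 10β-hydroxy-9α-(phenylselanyl) lactone | C[C@]1(O)[C@H]([Se]c2ccccc2)C[C@@H](C(C)=C)[C@H](O3)[C@@H]1CC3=O
F4 | step 5 | selenoxide of F3 | C[C@]1(O)[C@H]([Se](=O)c2ccccc2)C[C@@H](C(C)=C)[C@H](O3)[C@@H]1CC3=O
F5 | step 5 | 10β-hydroxy-8-ene lactone (tertiary allylic alcohol) | C[C@]1(O)C=C[C@@H](C(C)=C)[C@H](O3)[C@@H]1CC3=O
F6 | step 13 | C12 allylic chloride of 23 [7β-(3-chloroprop-1-en-2-yl)] | C=C[C@@]1(C)C[C@@H](OC(=O)/C(C)=C\COC(C)=O)[C@@H](C(=C)CCl)[C@H](O2)[C@@H]1C(=C)CO[Si]2(C(C)(C)C)C(C)(C)C
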